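**Strategy.** Rings are lettered A (2,4,6-trihydroxyphenoxy end) to F. Ring D is read as a folded triketide: C3 (OH) is an ester carbon, C5 (OH) a ketone, C1 (O–ring C) an enol ether carbon and C4 (O–ring E) the terminal α-carbon of a 3,5-dioxohexanoate. Everything rests on cutting the C3–C4 bond of ring D. One base-mediated Claisen (Dieckmann) closure of a methyl (E)-3-aryloxy-6-aryloxy-5-oxohex-2-enoate makes that bond and aromatises, so ring D is born with both diaryl ether links and its hindered C4–O bond is never formed by coupling. The precursor arises from γ-acylation of an aryloxycrotonate dienolate with a Weinreb amide; rings B and A are then added by Ullmann couplings.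

Key step: step 9

Remark on the chemistry: the target has no stereocentre. The only stereo-element on the way is the E enol ether of 14 and 17 (aryloxy trans to the ester, so the ester and the C4 arm are cis). The C4 enolate formed in step 9 lets the two geometries interconvert, so a minor Z content is assumed to be harmless.

Assumption: compounds 1, 2, 6, 13, 22 and 26 are taken as commercial.

**Route**

Step 1
Reactants: 1 2-bromo-3,4,5-trimethoxybenzaldehyde; 2 3,4,5-trimethoxyphenol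
Product: 3 3,4,5-trimethoxy-2-(3,4,5-trimethoxyphenoxy)benzaldehyde
Conditions: CuI (10 mol%), N,N-dimethylglycine·HCl (30 mol%), Cs2CO3, 1,4-dioxane, 100 °C
Reagents that add atoms: none
Why: Ullmann diaryl ether synthesis: the ortho-formyl group activates the C–Br bond of 1 towards copper insertion and the electron-rich phenoxide of 2 is a competent nucleophile, so C–O coupling should occur at C2 despite the flanking methoxy group, with the aldehyde (no α-hydrogen) surviving the carbonate base.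

Step 2
Reactants: 3 3,4,5-trimethoxy-2-(3,4,5-trimethoxyphenoxy)benzaldehyde
Product: 5 3,4,5-trimethoxy-2-(3,4,5-trimethoxyphenoxy)phenol, via aryl formate 4 (not isolated)
Conditions: mCPBA, CH2Cl2, 0 °C to rt; then K2CO3 (cat.), MeOH, rt
Reagents that add atoms: 3-chloroperoxybenzoic acid (mCPBA), O=C(OO)c1cccc(Cl)c1
Why: Baeyer–Villiger oxidation in its Dakin-type sense: the aryl group bearing ortho-aryloxy and para-methoxy donors should migrate to oxygen in preference to hydride, and the formate 4 is then removed by base-catalysed transesterification with methanol.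

Step 3
Reactants: 5 3,4,5-trimethoxy-2-(3,4,5-trimethoxyphenoxy)phenol; 6 2-chloro-N-methoxy-N-methylacetamide
Product: 7 N-methoxy-N-methyl-2-[3,4,5-trimethoxy-2-(3,4,5-trimethoxyphenoxy)phenoxy]acetamide
Conditions: K2CO3, NaI (cat.), DMF, 60 °C
Reagents that add atoms: none
Why: Williamson ether synthesis: SN2 displacement of the α-chloro amide (as its iodide, formed by Finkelstein exchange) by the phenoxide of 5 should install the two-carbon unit that becomes C5 and C6 of the chain, already as a Weinreb amide.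

Step 4
Reactants: 2 3,4,5-trimethoxyphenol
Product: 8 5-(benzyloxy)-1,2,3-trimethoxybenzene
Conditions: BnBr, K2CO3, acetone, reflux
Reagents that add atoms: benzyl bromide, BrCc1ccccc1
Why: Williamson ether synthesis: benzylation of the phenoxide gives the ether that later masks the ring C hydroxyl destined to carry ring B.

Step 5
Reactants: 8 5-(benzyloxy)-1,2,3-trimethoxybenzene
Product: 10 6-(benzyloxy)-2,3,4-trimethoxybenzaldehyde, via iminium chloride 9 (not isolated)
Conditions: POCl3, DMF, 0 °C to rt; then H2O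
Reagents that add atoms: N,N-dimethylformamide, CN(C)C=O; water, O; phosphoryl chloride, O=P(Cl)(Cl)Cl (supplies only the chloride counter-ion of 9)
Why: Vilsmeier–Haack formylation: the two open positions of the tetra-alkoxybenzene are equivalent by symmetry and strongly activated (ortho to benzyloxy, ortho and para to methoxy), so one aldehyde should form after hydrolysis of iminium salt 9.

Step 6
Reactants: 10 6-(benzyloxy)-2,3,4-trimethoxybenzaldehyde
Product: 12 6-(benzyloxy)-2,3,4-trimethoxyphenol, via aryl formate 11 (not isolated)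
Conditions: mCPBA, CH2Cl2, 0 °C to rt; then K2CO3 (cat.), MeOH, rt
Reagents that add atoms: 3-chloroperoxybenzoic acid (mCPBA), O=C(OO)c1cccc(Cl)c1
Why: Baeyer–Villiger oxidation (Dakin-type): the aryl group with two ortho alkoxy groups and a para methoxy group should migrate cleanly, and methanolysis of formate 11 frees the phenol that lies between the benzyloxy and methoxy groups.

Step 7
Reactants: 12 6-(benzyloxy)-2,3,4-trimethoxyphenol; 13 methyl but-2-ynoate
Product: 14 methyl (E)-3-[6-(benzyloxy)-2,3,4-trimethoxyphenoxy]but-2-enoate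
Conditions: Cs2CO3 (20 mol%), DMF, 60 °C
Reagents that add atoms: none
Why: Base-catalysed oxa-Michael addition of the phenoxide to the alkynoate: attack at C3 followed by protonation should give the β-aryloxy crotonate, and reversible addition under the basic conditions is expected to settle on the E isomer (aryloxy trans to the ester), the more stable geometry of β-oxy crotonates.

Step 8
Reactants: 14 methyl (E)-3-[6-(benzyloxy)-2,3,4-trimethoxyphenoxy]but-2-enoate; 7 N-methoxy-N-methyl-2-[3,4,5-trimethoxy-2-(3,4,5-trimethoxyphenoxy)phenoxy]acetamide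
Product: 17 methyl (E)-3-[6-(benzyloxy)-2,3,4-trimethoxyphenoxy]-5-oxo-6-[3,4,5-trimethoxy-2-(3,4,5-trimethoxyphenoxy)phenoxy]hex-2-enoate, via lithium dienolate 15 (not isolated), via lithium hemiaminal adduct 16 (not isolated)
Conditions: LiN(iPr)2 (LDA), THF, −78 °C; then 7, −78 to −40 °C; then AcOH, −78 °C
Reagents that add atoms: lithium diisopropylamide, [Li+].CC(C)[N-]C(C)C (supplies only the lithium of 15 and 16)
Why: Vinylogous Claisen condensation: γ-deprotonation of 14 gives dienolate 15, whose γ-carbon (the site favoured for 3-oxygenated crotonate dienolates with carbonyl electrophiles) should add to the Weinreb amide, and the chelated adduct 16 releases the ketone only on the cold acidic quench, which should rule out double addition, proton transfer to unreacted dienolate and lactonisation while the E geometry is kept at −78 °C.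

Step 9
Reactants: 17 methyl (E)-3-[6-(benzyloxy)-2,3,4-trimethoxyphenoxy]-5-oxo-6-[3,4,5-trimethoxy-2-(3,4,5-trimethoxyphenoxy)phenoxy]hex-2-enoate
Product: 19 5-[6-(benzyloxy)-2,3,4-trimethoxyphenoxy]-2-[3,4,5-trimethoxy-2-(3,4,5-trimethoxyphenoxy)phenoxy]benzene-1,3-diol, via cyclohexenedione tautomer 18 (not isolated)
Conditions: NaOMe (5 equiv), degassed MeOH–THF, 65 °C, argon; then 1 M HCl
Reagents that add atoms: none
Why: Methoxide in methanol equilibrates the chain among its enolates, mainly the unreactive C4 enolate; the minor C6 enolate, stabilised by the ketone and by the α-aryloxy group of ring E, should add to the ester carbonyl, methoxide leaves, and dione 18 enolises to the aromatic resorcinol 19, whose phenoxide is a thermodynamic sink. The closest known reaction type is the Claisen (Dieckmann) cyclisation of 3,5-dioxohexanoate esters and of their 3-O-alkyl enol ethers to phloroglucinol and resorcinol derivatives. Ring D closes in the 6-(enolexo)-exo-trig mode, with the E enol ether placing the ester and the ketone arm on the same side of the C2=C3 bond. No stereocentre is created, because the sp3 carbon of 18 is lost on aromatisation. The selectivity required is carbon–carbon bond formation at C6 in preference to closure through the ketone oxygen (the 2-pyranone, F8 below) and to displacement of the ring C aryloxide at C3; the lactone is reopened by methanolysis and can only be a reservoir, and the predominant C4 enolate is not electrophilic at C3.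

Step 10
Reactants: 19 5-[6-(benzyloxy)-2,3,4-trimethoxyphenoxy]-2-[3,4,5-trimethoxy-2-(3,4,5-trimethoxyphenoxy)phenoxy]benzene-1,3-diol
Product: 20 1-(benzyloxy)-2-{3,5-dimethoxy-4-[3,4,5-trimethoxy-2-(3,4,5-trimethoxyphenoxy)phenoxy]phenoxy}-3,4,5-trimethoxybenzene
Conditions: MeI, K2CO3, DMF, rt
Reagents that add atoms: iodomethane, CI
Why: Williamson O-methylation: both ring D phenoxides are alkylated so that every hydroxyl except the benzyl-protected one on ring C is a methyl ether and cannot compete in the later arylations.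

Step 11
Reactants: 20 1-(benzyloxy)-2-{3,5-dimethoxy-4-[3,4,5-trimethoxy-2-(3,4,5-trimethoxyphenoxy)phenoxy]phenoxy}-3,4,5-trimethoxybenzene
Product: 21 2-{3,5-dimethoxy-4-[3,4,5-trimethoxy-2-(3,4,5-trimethoxyphenoxy)phenoxy]phenoxy}-3,4,5-trimethoxyphenol
Conditions: H2 (1 atm), 10% Pd/C, EtOAc–MeOH, rt
Reagents that add atoms: none
Why: Catalytic hydrogenolysis of the benzyl ether: the benzylic C–O bond is cleaved on palladium while methyl ethers and diaryl ethers are inert, exposing the single phenol on ring C.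

Step 12
Reactants: 21 2-{3,5-dimethoxy-4-[3,4,5-trimethoxy-2-(3,4,5-trimethoxyphenoxy)phenoxy]phenoxy}-3,4,5-trimethoxyphenol; 22 4-bromo-3,5-dimethoxybenzaldehyde
Product: 23 4-(2-{3,5-dimethoxy-4-[3,4,5-trimethoxy-2-(3,4,5-trimethoxyphenoxy)phenoxy]phenoxy}-3,4,5-trimethoxyphenoxy)-3,5-dimethoxybenzaldehyde
Conditions: CuI (20 mol%), N,N-dimethylglycine·HCl (40 mol%), Cs2CO3, 1,4-dioxane, 105 °C
Reagents that add atoms: none
Why: Ullmann diaryl ether synthesis: the para-formyl group activates the C–Br bond between the two methoxy groups of 22 and serves as the masked C1 oxygen of ring B, so copper-catalysed coupling with the phenoxide of 21 should give the ring B–C ether.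

Step 13
Reactants: 23 4-(2-{3,5-dimethoxy-4-[3,4,5-trimethoxy-2-(3,4,5-trimethoxyphenoxy)phenoxy]phenoxy}-3,4,5-trimethoxyphenoxy)-3,5-dimethoxybenzaldehyde
Product: 25 4-(2-{3,5-dimethoxy-4-[3,4,5-trimethoxy-2-(3,4,5-trimethoxyphenoxy)phenoxy]phenoxy}-3,4,5-trimethoxyphenoxy)-3,5-dimethoxyphenol, via aryl formate 24 (not isolated)
Conditions: mCPBA, CH2Cl2, 0 °C to rt; then K2CO3 (cat.), MeOH, rt
Reagents that add atoms: 3-chloroperoxybenzoic acid (mCPBA), O=C(OO)c1cccc(Cl)c1
Why: Baeyer–Villiger oxidation (Dakin-type): the 4-aryloxy-3,5-dimethoxyphenyl group should migrate as 3,4,5-trialkoxyphenyl groups do, and methanolysis of formate 24 gives the ring B phenol, which has no ortho substituent.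

Step 14
Reactants: 25 4-(2-{3,5-dimethoxy-4-[3,4,5-trimethoxy-2-(3,4,5-trimethoxyphenoxy)phenoxy]phenoxy}-3,4,5-trimethoxyphenoxy)-3,5-dimethoxyphenol; 26 2-iodo-1,3,5-trimethoxybenzene
Product: 27 5-(4-{6-[2,6-dimethoxy-4-(2,4,6-trimethoxyphenoxy)phenoxy]-2,3,4-trimethoxyphenoxy}-2,6-dimethoxyphenoxy)-1,2,3-trimethoxy-4-(3,4,5-trimethoxyphenoxy)benzene
Conditions: CuI (20 mol%), picolinic acid (40 mol%), K3PO4, DMSO, 100 °C
Reagents that add atoms: none
Why: Ullmann diaryl ether synthesis: the unhindered phenoxide of 25 should couple with the di-ortho-methoxy aryl iodide under picolinic acid-assisted copper catalysis, a ligand system suited to hindered, electron-rich iodides, installing ring A.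

Step 15
Reactants: 27 5-(4-{6-[2,6-dimethoxy-4-(2,4,6-trimethoxyphenoxy)phenoxy]-2,3,4-trimethoxyphenoxy}-2,6-dimethoxyphenoxy)-1,2,3-trimethoxy-4-(3,4,5-trimethoxyphenoxy)benzene
Product: 28 5-(4-{6-[2,6-dihydroxy-4-(2,4,6-trihydroxyphenoxy)phenoxy]-2,3,4-trihydroxyphenoxy}-2,6-dihydroxyphenoxy)-4-(3,4,5-trihydroxyphenoxy)benzene-1,2,3-triol (CNP0114537.0)
Conditions: BBr3 (excess), CH2Cl2, −78 °C to rt, argon; then H2O, 0 °C
Reagents that add atoms: none
Why: Lewis acid-mediated cleavage of aryl methyl ethers: each methoxy oxygen coordinates BBr3 and bromide removes the methyl group by SN2, whereas the five diaryl ether bonds offer no sp3 carbon for attack and should survive, so hydrolysis of the aryl borates under argon should release all sixteen hydroxyls.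

**Compound list**

1 | 2-bromo-3,4,5-trimethoxybenzaldehyde | COc1cc(C=O)c(Br)c(OC)c1OC | starting material
2 | 3,4,5-trimethoxyphenol | COc1cc(O)cc(OC)c1OC | starting material
3 | 3,4,5-trimethoxy-2-(3,4,5-trimethoxyphenoxy)benzaldehyde | COc1cc(C=O)c(Oc2cc(OC)c(OC)c(OC)c2)c(OC)c1OC | intermediate
4 | 3,4,5-trimethoxy-2-(3,4,5-trimethoxyphenoxy)phenyl formate | COc1cc(OC=O)c(Oc2cc(OC)c(OC)c(OC)c2)c(OC)c1OC | intermediate (not isolated)
5 | 3,4,5-trimethoxy-2-(3,4,5-trimethoxyphenoxy)phenol | COc1cc(O)c(Oc2cc(OC)c(OC)c(OC)c2)c(OC)c1OC | intermediate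
6 | 2-chloro-N-methoxy-N-methylacetamide | CON(C)C(=O)CCl | starting material
7 | N-methoxy-N-methyl-2-[3,4,5-trimethoxy-2-(3,4,5-trimethoxyphenoxy)phenoxy]acetamide | CON(C)C(=O)COc1cc(OC)c(OC)c(OC)c1Oc1cc(OC)c(OC)c(OC)c1 | intermediate
8 | 5-(benzyloxy)-1,2,3-trimethoxybenzene | COc1cc(OCc2ccccc2)cc(OC)c1OC | intermediate
9 | [6-(benzyloxy)-2,3,4-trimethoxybenzylidene]dimethyliminium chloride | C[N+](C)=Cc1c(OCc2ccccc2)cc(OC)c(OC)c1OC.[Cl-] | intermediate (not isolated)
10 | 6-(benzyloxy)-2,3,4-trimethoxybenzaldehyde | O=Cc1c(OCc2ccccc2)cc(OC)c(OC)c1OC | intermediate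
11 | 6-(benzyloxy)-2,3,4-trimethoxyphenyl formate | O=COc1c(OCc2ccccc2)cc(OC)c(OC)c1OC | intermediate (not isolated)
12 | 6-(benzyloxy)-2,3,4-trimethoxyphenol | Oc1c(OCc2ccccc2)cc(OC)c(OC)c1OC | intermediate
13 | methyl but-2-ynoate | CC#CC(=O)OC | starting material
14 | methyl (E)-3-[6-(benzyloxy)-2,3,4-trimethoxyphenoxy]but-2-enoate | COC(=O)/C=C(/Oc1c(OCc2ccccc2)cc(OC)c(OC)c1OC)C | intermediate
15 | lithium 3-[6-(benzyloxy)-2,3,4-trimethoxyphenoxy]-1-methoxybuta-1,3-dien-1-olate | [Li+].COC([O-])=CC(=C)Oc1c(OCc2ccccc2)cc(OC)c(OC)c1OC | intermediate (not isolated)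
16 | lithium (E)-4-[6-(benzyloxy)-2,3,4-trimethoxyphenoxy]-6-methoxy-2-[methoxy(methyl)amino]-6-oxo-1-[3,4,5-trimethoxy-2-(3,4,5-trimethoxyphenoxy)phenoxy]hex-4-en-2-olate (racemic at C2) | [Li+].COC(=O)/C=C(/Oc1c(OCc2ccccc2)cc(OC)c(OC)c1OC)CC([O-])(COc1cc(OC)c(OC)c(OC)c1Oc1cc(OC)c(OC)c(OC)c1)N(C)OC | intermediate (not isolated)
17 | methyl (E)-3-[6-(benzyloxy)-2,3,4-trimethoxyphenoxy]-5-oxo-6-[3,4,5-trimethoxy-2-(3,4,5-trimethoxyphenoxy)phenoxy]hex-2-enoate | COC(=O)/C=C(/Oc1c(OCc2ccccc2)cc(OC)c(OC)c1OC)CC(=O)COc1cc(OC)c(OC)c(OC)c1Oc1cc(OC)c(OC)c(OC)c1 | intermediate (precursor of the key step)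
18 | 5-[6-(benzyloxy)-2,3,4-trimethoxyphenoxy]-2-[3,4,5-trimethoxy-2-(3,4,5-trimethoxyphenoxy)phenoxy]cyclohex-4-ene-1,3-dione (racemic at C2) | O=C1C=C(Oc2c(OCc3ccccc3)cc(OC)c(OC)c2OC)CC(=O)C1Oc1cc(OC)c(OC)c(OC)c1Oc1cc(OC)c(OC)c(OC)c1 | intermediate (not isolated)
19 | 5-[6-(benzyloxy)-2,3,4-trimethoxyphenoxy]-2-[3,4,5-trimethoxy-2-(3,4,5-trimethoxyphenoxy)phenoxy]benzene-1,3-diol | Oc1cc(Oc2c(OCc3ccccc3)cc(OC)c(OC)c2OC)cc(O)c1Oc1cc(OC)c(OC)c(OC)c1Oc1cc(OC)c(OC)c(OC)c1 | intermediate (product of the key step)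
20 | 1-(benzyloxy)-2-{3,5-dimethoxy-4-[3,4,5-trimethoxy-2-(3,4,5-trimethoxyphenoxy)phenoxy]phenoxy}-3,4,5-trimethoxybenzene | COc1cc(Oc2c(OCc3ccccc3)cc(OC)c(OC)c2OC)cc(OC)c1Oc1cc(OC)c(OC)c(OC)c1Oc1cc(OC)c(OC)c(OC)c1 | intermediate
21 | 2-{3,5-dimethoxy-4-[3,4,5-trimethoxy-2-(3,4,5-trimethoxyphenoxy)phenoxy]phenoxy}-3,4,5-trimethoxyphenol | COc1cc(Oc2c(O)cc(OC)c(OC)c2OC)cc(OC)c1Oc1cc(OC)c(OC)c(OC)c1Oc1cc(OC)c(OC)c(OC)c1 | intermediate
22 | 4-bromo-3,5-dimethoxybenzaldehyde | COc1cc(C=O)cc(OC)c1Br | starting material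
23 | 4-(2-{3,5-dimethoxy-4-[3,4,5-trimethoxy-2-(3,4,5-trimethoxyphenoxy)phenoxy]phenoxy}-3,4,5-trimethoxyphenoxy)-3,5-dimethoxybenzaldehyde | COc1cc(C=O)cc(OC)c1Oc1cc(OC)c(OC)c(OC)c1Oc1cc(OC)c(Oc2cc(OC)c(OC)c(OC)c2Oc2cc(OC)c(OC)c(OC)c2)c(OC)c1 | intermediate
24 | 4-(2-{3,5-dimethoxy-4-[3,4,5-trimethoxy-2-(3,4,5-trimethoxyphenoxy)phenoxy]phenoxy}-3,4,5-trimethoxyphenoxy)-3,5-dimethoxyphenyl formate | COc1cc(OC=O)cc(OC)c1Oc1cc(OC)c(OC)c(OC)c1Oc1cc(OC)c(Oc2cc(OC)c(OC)c(OC)c2Oc2cc(OC)c(OC)c(OC)c2)c(OC)c1 | intermediate (not isolated)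
25 | 4-(2-{3,5-dimethoxy-4-[3,4,5-trimethoxy-2-(3,4,5-trimethoxyphenoxy)phenoxy]phenoxy}-3,4,5-trimethoxyphenoxy)-3,5-dimethoxyphenol | COc1cc(O)cc(OC)c1Oc1cc(OC)c(OC)c(OC)c1Oc1cc(OC)c(Oc2cc(OC)c(OC)c(OC)c2Oc2cc(OC)c(OC)c(OC)c2)c(OC)c1 | intermediate
26 | 2-iodo-1,3,5-trimethoxybenzene | COc1cc(OC)c(I)c(OC)c1 | starting material
27 | 5-(4-{6-[2,6-dimethoxy-4-(2,4,6-trimethoxyphenoxy)phenoxy]-2,3,4-trimethoxyphenoxy}-2,6-dimethoxyphenoxy)-1,2,3-trimethoxy-4-(3,4,5-trimethoxyphenoxy)benzene (hexadeca-O-methyl ether of 28) | COc1cc(OC)c(Oc2cc(OC)c(Oc3cc(OC)c(OC)c(OC)c3Oc3cc(OC)c(Oc4cc(OC)c(OC)c(OC)c4Oc4cc(OC)c(OC)c(OC)c4)c(OC)c3)c(OC)c2)c(OC)c1 | intermediate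
28 | 5-(4-{6-[2,6-dihydroxy-4-(2,4,6-trihydroxyphenoxy)phenoxy]-2,3,4-trihydroxyphenoxy}-2,6-dihydroxyphenoxy)-4-(3,4,5-trihydroxyphenoxy)benzene-1,2,3-triol (CNP0114537.0) | Oc1cc(O)c(Oc2cc(O)c(Oc3cc(O)c(O)c(O)c3Oc3cc(O)c(Oc4cc(O)c(O)c(O)c4Oc4cc(O)c(O)c(O)c4)c(O)c3)c(O)c2)c(O)c1 | target

**Step count and risks**

Total step count: 15. Longest linear sequence: 12 steps (2 → 8 → 10 → 12 → 14 → 17 → 19 → 20 → 21 → 23 → 25 → 27 → 28, steps 4 to 15). The ring E–F arm (steps 1 to 3) joins at step 8.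

The three steps most likely to fail:

Step 9 (key cyclisation). The chain may close through the ketone oxygen and rest as the 2-pyranone. Alternatively, methoxide may expel the ring C aryloxide by conjugate addition–elimination before C6 reaches the ester. The fallback gives up ring construction and brings ring D in as a ready-made arene, setting out from 5 and 8 and coming back at 20.
- Phenol 5 is coupled with 22 (CuI, N,N-dimethylglycine·HCl, Cs2CO3, dioxane, 100 °C) to give 3,5-dimethoxy-4-[3,4,5-trimethoxy-2-(3,4,5-trimethoxyphenoxy)phenoxy]benzaldehyde F1.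
- Baeyer–Villiger oxidation with mCPBA gives 3,5-dimethoxy-4-[3,4,5-trimethoxy-2-(3,4,5-trimethoxyphenoxy)phenoxy]phenyl formate F2. Methanolysis (K2CO3, MeOH) then gives 3,5-dimethoxy-4-[3,4,5-trimethoxy-2-(3,4,5-trimethoxyphenoxy)phenoxy]phenol F3.
- Separately, 8 is iodinated with N-iodosuccinimide in MeCN at one of its two equivalent ring positions to give 1-(benzyloxy)-2-iodo-3,4,5-trimethoxybenzene F4.
- Ullmann coupling of the unhindered phenol F3 with F4 (CuI, picolinic acid, K3PO4, DMSO, 100 °C) should deliver 20 directly, and the route goes on with step 11.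

Step 8 (γ-acylation). The dienolate may react through its α-carbon, it may simply deprotonate the amide, or it may lose the ring C aryloxide by β-elimination on warming. The fallback makes the same carbon chain from a dianion that is known to acylate at its terminus and introduces the aryl enol ether afterwards. It sets out from 7 and 12 and comes back at 17.
- The dianion of methyl acetoacetate (COC(=O)CC(C)=O; NaH, then n-BuLi, THF, 0 °C) is acylated with 7 to give methyl 3,5-dioxo-6-[3,4,5-trimethoxy-2-(3,4,5-trimethoxyphenoxy)phenoxy]hexanoate F5.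
- Lactonisation (DBU, toluene, 80 °C) gives 4-hydroxy-6-{[3,4,5-trimethoxy-2-(3,4,5-trimethoxyphenoxy)phenoxy]methyl}-2H-pyran-2-one F6.
- Bu4NBr and P2O5 in toluene at 100 °C convert it into 4-bromo-6-{[3,4,5-trimethoxy-2-(3,4,5-trimethoxyphenoxy)phenoxy]methyl}-2H-pyran-2-one F7.
- Addition–elimination of the phenoxide of 12 (K2CO3, DMF) gives 4-[6-(benzyloxy)-2,3,4-trimethoxyphenoxy]-6-{[3,4,5-trimethoxy-2-(3,4,5-trimethoxyphenoxy)phenoxy]methyl}-2H-pyran-2-one F8.
- Methanolysis of the lactone of F8 with NaOMe in MeOH should regenerate 17 as its enolate in the flask. The ring fixes the ester and the ketone arm cis, which is the E geometry, and 17 then enters step 9 under the same conditions.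

Step 12 (first ring B coupling). Carbon–oxygen bond formation between an ortho-aryloxy phenol and a bromide flanked by two methoxy groups may be slow, leaving room for hydrodebromination or base-induced loss of the aldehyde. The fallback repeats the tactic of ring D for ring B, so that neither ether bond of ring B needs a copper coupling. It sets out from 21 and comes back at 27, replacing steps 12 to 14.
- Phenol 21 is alkylated with 6 (K2CO3, NaI, DMF) to give N-methoxy-N-methyl-2-(2-{3,5-dimethoxy-4-[3,4,5-trimethoxy-2-(3,4,5-trimethoxyphenoxy)phenoxy]phenoxy}-3,4,5-trimethoxyphenoxy)acetamide F9.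
- Commercial 2,4,6-trimethoxyphenol (COc1cc(OC)c(O)c(OC)c1) is added to 13 (Cs2CO3 cat., DMF) to give methyl (E)-3-(2,4,6-trimethoxyphenoxy)but-2-enoate F10.
- F10 is deprotonated with LiN(iPr)2 at −78 °C and acylated with F9 to give methyl (E)-6-(2-{3,5-dimethoxy-4-[3,4,5-trimethoxy-2-(3,4,5-trimethoxyphenoxy)phenoxy]phenoxy}-3,4,5-trimethoxyphenoxy)-5-oxo-3-(2,4,6-trimethoxyphenoxy)hex-2-enoate F11.
- Cyclisation with NaOMe in MeOH gives 2-(2-{3,5-dimethoxy-4-[3,4,5-trimethoxy-2-(3,4,5-trimethoxyphenoxy)phenoxy]phenoxy}-3,4,5-trimethoxyphenoxy)-5-(2,4,6-trimethoxyphenoxy)benzene-1,3-diol F12.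
- Methylation of F12 (MeI, K2CO3, DMF) gives 27.

**Further compounds**

F1 | step 9 | 3,5-dimethoxy-4-[3,4,5-trimethoxy-2-(3,4,5-trimethoxyphenoxy)phenoxy]benzaldehyde | COc1cc(C=O)cc(OC)c1Oc1cc(OC)c(OC)c(OC)c1Oc1cc(OC)c(OC)c(OC)c1
F2 | step 9 | 3,5-dimethoxy-4-[3,4,5-trimethoxy-2-(3,4,5-trimethoxyphenoxy)phenoxy]phenyl formate | COc1cc(OC=O)cc(OC)c1Oc1cc(OC)c(OC)c(OC)c1Oc1cc(OC)c(OC)c(OC)c1
F3 | step 9 | 3,5-dimethoxy-4-[3,4,5-trimethoxy-2-(3,4,5-trimethoxyphenoxy)phenoxy]phenol | COc1cc(O)cc(OC)c1Oc1cc(OC)c(OC)c(OC)c1Oc1cc(OC)c(OC)c(OC)c1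
F4 | step 9 | 1-(benzyloxy)-2-iodo-3,4,5-trimethoxybenzene | COc1cc(OCc2ccccc2)c(I)c(OC)c1OC
F5 | step 8 | methyl 3,5-dioxo-6-[3,4,5-trimethoxy-2-(3,4,5-trimethoxyphenoxy)phenoxy]hexanoate | COC(=O)CC(=O)CC(=O)COc1cc(OC)c(OC)c(OC)c1Oc1cc(OC)c(OC)c(OC)c1
F6 | step 8 | 4-hydroxy-6-{[3,4,5-trimethoxy-2-(3,4,5-trimethoxyphenoxy)phenoxy]methyl}-2H-pyran-2-one | O=c1cc(O)cc(COc2cc(OC)c(OC)c(OC)c2Oc2cc(OC)c(OC)c(OC)c2)o1
F7 | step 8 | 4-bromo-6-{[3,4,5-trimethoxy-2-(3,4,5-trimethoxyphenoxy)phenoxy]methyl}-2H-pyran-2-one | O=c1cc(Br)cc(COc2cc(OC)c(OC)c(OC)c2Oc2cc(OC)c(OC)c(OC)c2)o1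
F8 | step 8 | 4-[6-(benzyloxy)-2,3,4-trimethoxyphenoxy]-6-{[3,4,5-trimethoxy-2-(3,4,5-trimethoxyphenoxy)phenoxy]methyl}-2H-pyran-2-one | O=c1cc(Oc2c(OCc3ccccc3)cc(OC)c(OC)c2OC)cc(COc2cc(OC)c(OC)c(OC)c2Oc2cc(OC)c(OC)c(OC)c2)o1
F9 | step 12 | N-methoxy-N-methyl-2-(2-{3,5-dimethoxy-4-[3,4,5-trimethoxy-2-(3,4,5-trimethoxyphenoxy)phenoxy]phenoxy}-3,4,5-trimethoxyphenoxy)acetamide | COc1cc(Oc2c(OCC(=O)N(C)OC)cc(OC)c(OC)c2OC)cc(OC)c1Oc1cc(OC)c(OC)c(OC)c1Oc1cc(OC)c(OC)c(OC)c1
F10 | step 12 | methyl (E)-3-(2,4,6-trimethoxyphenoxy)but-2-enoate | COC(=O)/C=C(/Oc1c(OC)cc(OC)cc1OC)C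
F11 | step 12 | methyl (E)-6-(2-{3,5-dimethoxy-4-[3,4,5-trimethoxy-2-(3,4,5-trimethoxyphenoxy)phenoxy]phenoxy}-3,4,5-trimethoxyphenoxy)-5-oxo-3-(2,4,6-trimethoxyphenoxy)hex-2-enoate | COC(=O)/C=C(/Oc1c(OC)cc(OC)cc1OC)CC(=O)COc1cc(OC)c(OC)c(OC)c1Oc1cc(OC)c(Oc2cc(OC)c(OC)c(OC)c2Oc2cc(OC)c(OC)c(OC)c2)c(OC)c1
F12 | step 12 | 2-(2-{3,5-dimethoxy-4-[3,4,5-trimethoxy-2-(3,4,5-trimethoxyphenoxy)phenoxy]phenoxy}-3,4,5-trimethoxyphenoxy)-5-(2,4,6-trimethoxyphenoxy)benzene-1,3-diol | Oc1cc(Oc2c(OC)cc(OC)cc2OC)cc(O)c1Oc1cc(OC)c(OC)c(OC)c1Oc1cc(OC)c(Oc2cc(OC)c(OC)c(OC)c2Oc2cc(OC)c(OC)c(OC)c2)c(OC)c1
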